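**In the flask.** A small charge of free enzyme, 0.01 mol% on 0.050 M of substrate, has been working in the flask you take over, and its product has nearly stopped rising. The charges, readings, options and questions stand here.

| flask | substrate | free enzyme | temperature | remark | time |
|---|---|---|---|---|---|
| Saturday's | 0.050 M | 0.01 mol% | 25 °C | the very flask that is asked about, followed so far |  |
| Sunday's | 0.034 M | 0.01 mol% | 10 °C | run made earlier |  |
| flask | 0.050 M | 0.01 mol% | 25 °C |  | 8.0 d |

- Saturday's (time / h: product / %): 25.0: 56.6; 50.0: 64.4; 72.0: 67.4; 96.0: 68.0; 120: 69.2
- Sunday's (time / h: product / %): 3.00: 13.9; 6.00: 22.9; 10.0: 28.9; 12.0: 31.8; 15.0: 34.2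

(each reading ± 1 percentage point)

- north-east: change nothing and wait 15 d more
- south-east: at 8.0 d take out 90% of the product then present, then wait 15 d
- east: at 8.0 d add free enzyme, 100% of the amount charged, then wait 15 d
- north: at 8.0 d raise the temperature by 25 K, then wait 15 d

- removed product is counted in
- additions bring no volume worth counting

* product, in percent of the substrate first charged, at 8.0 d
* the option that brings most further product ("none" if no option brings more than 2 percentage points) (north-east / south-east / east / north / none)
* product present, with what was taken out counted in, in percent of the substrate first charged, after north-east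
* product present, with what was taken out counted in, in percent of the substrate first charged, after north

**Stop ratio.** The last reading gives 2.25: this is product divided by the rest of the charge, the stop ratio, and equal halves, the symmetric case, put the zero of its scale at 1. At one temperature, a first-order balance between substrate and product keeps this ratio at any charge, since both sides scale together, whereas a fading catalyst leaves it free to move. Your two runs differ in charge and in temperature together, so they do not separate these readings of the stop.

**When you come.** From 72.0 h to 120 h the product gained 1.8 percentage points against a scatter of 1 point, so I expect about 69.2% at 8.0 d. Leave the bath alone: a fading catalyst is one reading of the stop, and no run here stands above 25 °C; I would try east, which tests that reading.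

**The forecast.** It differs from me: “So I read the plateaus as a reversible equilibrium”. It gave 69.5% now, 70% after north-east, 91% after north, and chose north.

**The result.** The flask gave 70.1%, 70.4% after north-east and 70.1% after north, and east was best, bringing 8.4 points more.

    substrate ⇌ dormant form (K = 0.570, k = 0.360 h⁻¹, Ea = 104 kJ mol⁻¹, ΔH = 21.0 kJ mol⁻¹)
    substrate + free enzyme → product + free enzyme, rate k2*[substrate]^3*[free enzyme]/(1 + ([substrate]/Kh2)^3) (0.0620 M, k = 3.40 × 10⁷ L³ mol⁻³ h⁻¹, Ea = 26.0 kJ mol⁻¹)
    free enzyme → unfolded enzyme (k = 0.0210 h⁻¹, Ea = 254 kJ mol⁻¹)
    (constants at 25 °C)

**The neighbour.** At 192 h this flask held 1.77% free enzyme and 98.2% unfolded enzyme, in percent of the catalyst charged, which is catalyst deactivation. Its stop ratio was 2.34. A first-order balance at the stop ratio read on Saturday gives 69.2% at any charge at 25 °C, but the neighbour with 0.20 M of substrate, its temperature, loading and time held, reached 95.9%, a stop ratio of 23.6, far above 2.25, with 2.6% of its substrate left.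

The earlier runs and the new flask are simulated with made-up constants; scatter was added.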